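**A small charge.** A few millimolar of free catalyst, against molar substrates, changes what the flask makes. At 4.00 h, Monday's 2.6 mM had given 3.7 % target and 30.6 % uncatalysed product, while Thursday's 38 mM had given 18.7 % and 11.4 %.

common to all: starting material 1.3 M

| flask | second substrate | coupling partner | free catalyst | remark | time |
|---|---|---|---|---|---|
| Monday's | 0.65 M | 0.65 M | 2.6 mM | run made earlier |  |
| Thursday's | 0.65 M | 0.65 M | 38 mM | run made earlier |  |
| zeta | 0.650 M | 0.650 M | 8.0 mM |  | 8.0 h |
| theta | 0.650 M | 0.650 M | 13 mM |  | 8.0 h |
| epsilon | 0.650 M | 0.650 M | 20 mM |  | 8.0 h |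
| beta | 0.650 M | 0.650 M | 50 mM |  | 8.0 h |
| alpha | 0.650 M | 0.650 M | 3.0 mM |  | 8.0 h |

| run | time / h | target / % | uncatalysed product / % |
|---|---|---|---|
| Monday's | 1.00 | 0.7 | 13.6 |
| Monday's | 2.00 | 1.4 | 22.9 |
| Monday's | 3.00 | 3.7 | 27.7 |
| Monday's | 4.00 | 3.7 | 30.6 |
| Thursday's | 1.00 | 14.7 | 9.7 |
| Thursday's | 2.00 | 17.5 | 11.0 |
| Thursday's | 3.00 | 18.1 | 11.5 |
| Thursday's | 4.00 | 18.7 | 11.4 |

(readings scatter by 0.5 percentage points)

* the flasks put in order of share of target in all that became target or uncatalysed product, best first, at 8.0 h (zeta / theta / epsilon / beta / alpha)
* the share of target in all that became target or uncatalysed product of the flask you put first, at 8.0 h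
* the share of target in all that became target or uncatalysed product of the flask you put last, at 8.0 h

**Freeze something.** Let r be target over uncatalysed product. In Thursday's run r reads 1.52 at 1.00 h and 1.64 at 4.00 h, though both amounts grow. I therefore treat r as constant in time, and then a flask's share needs no clock.

**The chain.** Divide Thursday's last r by the catalyst charge C and you get 0.0432 /mM. Call this s, the selectivity factor: target over uncatalysed product, per amount of free catalyst charged. If s holds, r = sC and the share is r/(1 + r), which rises with C. So my ranking follows the charge, with beta at 50 mM first and alpha at 3.0 mM last. I commit to 68.3 % for beta and 11.5 % for alpha.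

**The weak link.** The value of s is a reading from Thursday's run, so test it on Monday's run. With Monday's charge and its 30.6 % of uncatalysed product, s predicts 3.44 % target. The reading is 3.7 %, and each reading carries 0.5 percentage points.

**The forecast.** It takes r as 0.044 per mM of catalyst, calling the catalysed route “about first order in catalyst”. Its order is beta > epsilon > theta > zeta > alpha, with 68 % on top and 12 % at the bottom, a little above my low share.

**The flask.** The flasks give beta > epsilon > theta > zeta > alpha, with 68.3 % in beta and 11.4 % in alpha.

    starting material + free catalyst ⇌ catalyst intermediate A (K = 1.30 /M, k = 160 /M/h)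
    coupling partner + catalyst intermediate A → free catalyst + target (k = 28.0 /M/h)
    second substrate + free catalyst ⇌ catalyst intermediate B (K = 0.920 /M, k = 140 /M/h)
    coupling partner + catalyst intermediate B → free catalyst + second product (k = 92.0 /M/h)
    starting material + coupling partner → uncatalysed product (k = 0.290 /M/h)

Beta's 9.45 % of uncatalysed product, multiplied by sC, gives 20.4 % target, and beta holds 20.4 %. But a share is not a yield: in beta the coupling partner, the limiting reagent, stands at 0 %, with 68.4 % of the starting material left. Now take alpha's neighbour with 1.80 mM of free catalyst. There s gives r = 0.0778 and a share of 7.21 %, and that flask gives 7.19 %, with 39.0 % of the starting material charged as uncatalysed product.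

All runs are simulated with constants of no real substance.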